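Ring A (the 6,6-dimethylcyclohexadienone; C1 = ring carbonyl, C2 = acyl-bearing carbon, C3, C4 = bridge-bearing carbon, C5, C6 = CMe2) is cut into a C4–C5–C6–C1 unit and a C2–C3 unit. In the key step 3-ethoxy-4,4-dimethylcyclobutenone opens to a vinylketene that takes up an ynol ether carrying the future butanoyl chain: C1–C2 and C3–C4 form in one operation and 6π closure onto C6 gives the dienone. The step exploits the quaternary C6, which blocks aromatisation, and the 1,3,5-oxygen pattern of ring A. Rings C and B are then joined to ring A through two Mannich-derived methylene bridges.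

Key step: step 3

Remark: the structure is taken exactly as drawn in the SMILES (no stereocentre, enol tautomers as written; ring B = central butanoylphloroglucinol, ring C = the O-methylated ring); compounds 8, 10, 12 and 13 are racemic or diastereomeric mixtures whose stereocentres are cleared before the target.

Step 1
Reactants: 1 isobutyryl chloride; 2 ethoxyacetylene
Product: 4 3-ethoxy-4,4-dimethylcyclobut-2-en-1-one, via dimethylketene 3 (not isolated)
Conditions: Et3N, Et2O, 0 °C → rt
Reagents that add atoms: none
Why: Dehydrochlorination of 1 by Et3N generates dimethylketene, whose ketene–alkyne [2+2] cycloaddition with the ynol ether is regioselective (alkyne CH carbon onto the ketene carbonyl carbon) and should give the 3-alkoxycyclobutenone.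

Step 2
Reactants: 2 ethoxyacetylene; 5 butanal
Product: 8 triethyl[(1-ethoxyhex-1-yn-3-yl)oxy]silane (racemic), via lithium ethoxyacetylide 6 (not isolated), via lithium 1-ethoxyhex-1-yn-3-olate 7 (not isolated)
Conditions: n-BuLi, THF, −78 °C; butanal; then Et3SiCl, −78 °C → rt
Reagents that add atoms: chlorotriethylsilane, CC[Si](Cl)(CC)CC
Why: Acetylide 1,2-addition to the aldehyde followed by O-silylation of the lithium alkoxide in the same flask should give the protected propargylic ether; the carbinol stereocentre is not controlled and is removed by oxidation in step 5.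

Step 3
Reactants: 4 3-ethoxy-4,4-dimethylcyclobut-2-en-1-one; 8 triethyl[(1-ethoxyhex-1-yn-3-yl)oxy]silane (1.5 equiv)
Product: 12 3,5-diethoxy-6,6-dimethyl-2-[1-(triethylsilyloxy)butyl]cyclohexa-2,4-dien-1-one (racemic), via vinylketene 9 (not isolated), via vinylcyclobutenone 10 (not isolated), via dienylketene 11 (not isolated)
Conditions: toluene, 85 °C, sealed tube, argon
Reagents that add atoms: none
Why: Heating opens 4 by 4π electrocyclic ring opening (release of four-membered-ring strain) to vinylketene 9; the carbon of ynol ether 8 that bears the silyloxybutyl group (future C2) attacks the ketene carbon (C1) while the ethoxy-bearing alkyne carbon (C3) bonds to the ketene α-carbon (C4) in a regioselective [2+2] cycloaddition to 10, which opens again to dienylketene 11 and closes by 6π electrocyclisation between C1 and the gem-dimethyl carbon C6. The closest known reaction is the Danheiser annulation of cyclobutenones with alkoxyalkynes, in the cyclohexadienone-forming variant followed by 4,4-disubstituted cyclobutenones. The transient four-membered ring is closed by ketene–alkyne [2+2] cycloaddition and ring A by thermal disrotatory 6π electrocyclisation of the dienylketene isomer in which the ketene and the C5=C6 unit are cis; the ring openings are reversible, so the unproductive isomer is recycled. No stereocentre is created in 12 (the racemic carbinol carbon is carried in from 8), and the sp3 ring carbon of 10 is lost on opening. The step needs regioselectivity in the [2+2] event, secured by the matched polarisation of ketene (electrophilic at C1) and ynol ether (nucleophilic at the carbon remote from oxygen), and chemoselectivity for capture of 9 over ketene dimerisation or 1,5-hydrogen shift, secured by the excess of the electron-rich alkyne. Because C6 carries two methyl groups the product cannot tautomerise to a phenol and is delivered at the dienone level of ring A with the oxygens on C1, C3 and C5 in place.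

Step 4
Reactants: 12 3,5-diethoxy-6,6-dimethyl-2-[1-(triethylsilyloxy)butyl]cyclohexa-2,4-dien-1-one
Product: 13 3,5-diethoxy-2-(1-hydroxybutyl)-6,6-dimethylcyclohexa-2,4-dien-1-one (racemic)
Conditions: Bu4NF, AcOH, THF, 0 °C
Reagents that add atoms: none
Why: Fluoride-mediated desilylation under buffered conditions should cleave the Si–O bond while leaving the acid-sensitive dienol ethers untouched.

Step 5
Reactants: 13 3,5-diethoxy-2-(1-hydroxybutyl)-6,6-dimethylcyclohexa-2,4-dien-1-one
Product: 14 2-butanoyl-3,5-diethoxy-6,6-dimethylcyclohexa-2,4-dien-1-one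
Conditions: Dess–Martin periodinane, pyridine, CH2Cl2, 0 °C → rt
Reagents that add atoms: none
Why: Dess–Martin oxidation of the secondary alcohol under pyridine buffering should give the ketone without acid-induced ionisation of the carbinol, and it clears the only stereocentre of the ring A series.

Step 6
Reactants: 14 2-butanoyl-3,5-diethoxy-6,6-dimethylcyclohexa-2,4-dien-1-one
Product: 15 2-butanoyl-3,5-dihydroxy-6,6-dimethylcyclohexa-2,4-dien-1-one (butyrylfilicinic acid)
Conditions: 2 M aq. HCl, THF, 50 °C
Reagents that add atoms: water, O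
Why: Enol ether hydrolysis: both ethoxy groups sit on vinylogous ester carbons, so protonation, addition of water and loss of ethanol should give the strongly enolised 2-acyl trione.

Step 7
Reactants: 16 phloroglucinol; 17 butanoyl chloride
Product: 18 1-(2,4,6-trihydroxyphenyl)butan-1-one
Conditions: AlCl3, nitrobenzene, rt → 60 °C; then ice, aq. HCl
Reagents that add atoms: none
Why: Friedel–Crafts C-acylation of the highly activated symmetric triol should stop at the mono-ketone because the first acyl group deactivates the ring.

Step 8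
Reactants: 19 2-methylphloroglucinol; 17 butanoyl chloride
Product: 20 1-(2,4,6-trihydroxy-3-methylphenyl)butan-1-one
Conditions: AlCl3, nitrobenzene, rt → 60 °C; then ice, aq. HCl
Reagents that add atoms: none
Why: Friedel–Crafts C-acylation; the two free ring positions of 19 are equivalent, so a single regioisomer should result.

Step 9
Reactants: 20 1-(2,4,6-trihydroxy-3-methylphenyl)butan-1-one
Product: 21 1-[4,6-bis(benzyloxy)-2-hydroxy-3-methylphenyl]butan-1-one
Conditions: BnBr (2.1 equiv), K2CO3, acetone, reflux
Reagents that add atoms: benzyl bromide, BrCc1ccccc1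
Why: Williamson ether synthesis: the para hydroxyl and the less hindered ortho hydroxyl should be alkylated first, while the hydroxyl flanked by the C-methyl group and the carbonyl stays free as the chelated phenol.

Step 10
Reactants: 21 1-[4,6-bis(benzyloxy)-2-hydroxy-3-methylphenyl]butan-1-one
Product: 22 1-[4,6-bis(benzyloxy)-2-methoxy-3-methylphenyl]butan-1-one
Conditions: MeI, K2CO3, DMF, 50 °C
Reagents that add atoms: iodomethane, CI
Why: Williamson O-methylation of the remaining hydrogen-bonded phenol under more forcing conditions should fix the methyl ether between the C-methyl group and the acyl group.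

Step 11
Reactants: 22 1-[4,6-bis(benzyloxy)-2-methoxy-3-methylphenyl]butan-1-one
Product: 23 1-(4,6-dihydroxy-2-methoxy-3-methylphenyl)butan-1-one
Conditions: H2 (1 atm), Pd/C, EtOAc–MeOH, rt
Reagents that add atoms: none
Why: Catalytic hydrogenolysis should cleave both benzyl ethers and leave the hindered aryl ketone and the methyl ether intact.

Step 12
Reactants: 23 1-(4,6-dihydroxy-2-methoxy-3-methylphenyl)butan-1-one; 18 1-(2,4,6-trihydroxyphenyl)butan-1-one (3 equiv)
Product: 25 1-[3-[(3-butanoyl-2,4,6-trihydroxyphenyl)methyl]-2,4-dihydroxy-6-methoxy-5-methylphenyl]butan-1-one, via Mannich salt 24 (not isolated)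
Conditions: Eschenmoser's salt (1.0 equiv), MeCN, rt; then 18, CH3CO2Na, 80 °C
Reagents that add atoms: N,N-dimethylmethyleneiminium iodide (Eschenmoser's salt), C=[N+](C)C.[I-]
Why: Phenol Mannich reaction at the only free ring carbon of 23, then thermal loss of dimethylamine to an ortho-quinone methide that is trapped by Michael-type C-alkylation of 18, used in excess to suppress double alkylation.

Step 13
Reactants: 15 2-butanoyl-3,5-dihydroxy-6,6-dimethylcyclohexa-2,4-dien-1-one; 25 1-[3-[(3-butanoyl-2,4,6-trihydroxyphenyl)methyl]-2,4-dihydroxy-6-methoxy-5-methylphenyl]butan-1-one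
Product: 27 2-butanoyl-4-[[3-butanoyl-5-[(3-butanoyl-2,6-dihydroxy-4-methoxy-5-methylphenyl)methyl]-2,4,6-trihydroxyphenyl]methyl]-3,5-dihydroxy-6,6-dimethylcyclohexa-2,4-dien-1-one (target), via Mannich salt 26 (not isolated)
Conditions: Eschenmoser's salt (1.0 equiv), MeCN, 0 °C → rt; then 25 (1.0 equiv), CH3CO2Na, rt → 40 °C
Reagents that add atoms: N,N-dimethylmethyleneiminium iodide (Eschenmoser's salt), C=[N+](C)C.[I-]
Why: Mannich reaction at C4 of 15 (the only CH of the enolised trione), then retro-Michael loss of dimethylamine gives the 4-methylene trione, which should be captured in a Michael addition by the single free carbon of ring B in 25 under mild conditions that limit bridge scrambling.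

Compound list
1 | isobutyryl chloride | CC(C)C(=O)Cl | starting material
2 | ethoxyacetylene | CCOC#C | starting material
3 | dimethylketene | CC(C)=C=O | intermediate
4 | 3-ethoxy-4,4-dimethylcyclobut-2-en-1-one | CCOC1=CC(=O)C1(C)C | intermediate
5 | butanal | CCCC=O | starting material
6 | lithium ethoxyacetylide | [Li+].[C-]#COCC | intermediate
7 | lithium 1-ethoxyhex-1-yn-3-olate (racemic) | [Li+].[O-]C(CCC)C#COCC | intermediate
8 | triethyl[(1-ethoxyhex-1-yn-3-yl)oxy]silane (racemic) | CCCC(O[Si](CC)(CC)CC)C#COCC | intermediate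
9 | 3-ethoxy-4-methylpenta-1,3-dien-1-one (vinylketene) | CCOC(C=C=O)=C(C)C | intermediate
10 | 3-ethoxy-4-(1-ethoxy-2-methylprop-1-en-1-yl)-2-[1-(triethylsilyloxy)butyl]cyclobut-2-en-1-one (diastereomer mixture) | CCCC(O[Si](CC)(CC)CC)C1=C(OCC)C(C(OCC)=C(C)C)C1=O | intermediate
11 | 3,5-diethoxy-6-methyl-2-[1-(triethylsilyloxy)butyl]hepta-1,3,5-trien-1-one (dienylketene, both double-bond isomers) | CCCC(O[Si](CC)(CC)CC)C(=C=O)C(OCC)=CC(OCC)=C(C)C | intermediate
12 | 3,5-diethoxy-6,6-dimethyl-2-[1-(triethylsilyloxy)butyl]cyclohexa-2,4-dien-1-one (racemic) | CCCC(O[Si](CC)(CC)CC)C1=C(OCC)C=C(OCC)C(C)(C)C1=O | intermediate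
13 | 3,5-diethoxy-2-(1-hydroxybutyl)-6,6-dimethylcyclohexa-2,4-dien-1-one (racemic) | CCCC(O)C1=C(OCC)C=C(OCC)C(C)(C)C1=O | intermediate
14 | 2-butanoyl-3,5-diethoxy-6,6-dimethylcyclohexa-2,4-dien-1-one | CCCC(=O)C1=C(OCC)C=C(OCC)C(C)(C)C1=O | intermediate
15 | 2-butanoyl-3,5-dihydroxy-6,6-dimethylcyclohexa-2,4-dien-1-one (butyrylfilicinic acid) | CCCC(=O)C1=C(O)C=C(O)C(C)(C)C1=O | intermediate
16 | phloroglucinol (benzene-1,3,5-triol) | Oc1cc(O)cc(O)c1 | starting material
17 | butanoyl chloride | CCCC(=O)Cl | starting material
18 | 1-(2,4,6-trihydroxyphenyl)butan-1-one | CCCC(=O)c1c(O)cc(O)cc1O | intermediate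
19 | 2-methylphloroglucinol (2-methylbenzene-1,3,5-triol) | Cc1c(O)cc(O)cc1O | starting material
20 | 1-(2,4,6-trihydroxy-3-methylphenyl)butan-1-one | CCCC(=O)c1c(O)cc(O)c(C)c1O | intermediate
21 | 1-[4,6-bis(benzyloxy)-2-hydroxy-3-methylphenyl]butan-1-one | CCCC(=O)c1c(O)c(C)c(OCc2ccccc2)cc1OCc1ccccc1 | intermediate
22 | 1-[4,6-bis(benzyloxy)-2-methoxy-3-methylphenyl]butan-1-one | CCCC(=O)c1c(OC)c(C)c(OCc2ccccc2)cc1OCc1ccccc1 | intermediate
23 | 1-(4,6-dihydroxy-2-methoxy-3-methylphenyl)butan-1-one | CCCC(=O)c1c(OC)c(C)c(O)cc1O | intermediate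
24 | 1-[3-[(dimethylamino)methyl]-2,4-dihydroxy-6-methoxy-5-methylphenyl]butan-1-one hydroiodide | CCCC(=O)c1c(OC)c(C)c(O)c(C[NH+](C)C)c1O.[I-] | intermediate
25 | 1-[3-[(3-butanoyl-2,4,6-trihydroxyphenyl)methyl]-2,4-dihydroxy-6-methoxy-5-methylphenyl]butan-1-one | CCCC(=O)c1c(OC)c(C)c(O)c(Cc2c(O)cc(O)c(C(=O)CCC)c2O)c1O | intermediate
26 | 2-butanoyl-4-[(dimethylamino)methyl]-3,5-dihydroxy-6,6-dimethylcyclohexa-2,4-dien-1-one hydroiodide | CCCC(=O)C1=C(O)C(C[NH+](C)C)=C(O)C(C)(C)C1=O.[I-] | intermediate
27 | 2-butanoyl-4-[[3-butanoyl-5-[(3-butanoyl-2,6-dihydroxy-4-methoxy-5-methylphenyl)methyl]-2,4,6-trihydroxyphenyl]methyl]-3,5-dihydroxy-6,6-dimethylcyclohexa-2,4-dien-1-one | CCCC(=O)C1=C(O)C(Cc2c(O)c(Cc3c(O)c(C)c(OC)c(C(=O)CCC)c3O)c(O)c(C(=O)CCC)c2O)=C(O)C(C)(C)C1=O | target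

Total step count: 13
Longest linear sequence: 6 steps (steps 8, 9, 10, 11, 12, 13 from 19; equally steps 1, 3, 4, 5, 6, 13 from 1)

Steps most likely to fail

Step 3. The branched, silyloxy-substituted ynol ether 8 may capture vinylketene 9 too slowly, so that ketene dimerisation, 1,5-hydrogen shift within 9 or thermal loss of ethylene from 8 take over. Fallback: setting out from 4, the same ring expansion is run with the unhindered parent ethoxyacetylene 2 (toluene, 80 °C, sealed tube) to give 3,5-diethoxy-6,6-dimethylcyclohexa-2,4-dien-1-one F1. Hydrolysis (aq. HCl, THF) gives filicinic acid F2. The side chain is then introduced by Friedel–Crafts C-acylation with butanoyl chloride 17 and AlCl3 in nitrobenzene at one of the two equivalent ring CH positions. The route is rejoined at 15.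

Step 9. Site discrimination between the two ortho hydroxyls may be insufficient, or alkylation may run on to the third hydroxyl. Fallback: setting out from 18, whose symmetry removes the site question, dibenzylation (BnBr, K2CO3, acetone) gives 1-[2,4-bis(benzyloxy)-6-hydroxyphenyl]butan-1-one F3. Magnesium-directed ortho-formylation next to the free phenol (MgCl2, Et3N, paraformaldehyde, MeCN, reflux) gives 4,6-bis(benzyloxy)-3-butanoyl-2-hydroxybenzaldehyde F4. O-Methylation (MeI, K2CO3, DMF) gives 4,6-bis(benzyloxy)-3-butanoyl-2-methoxybenzaldehyde F5. Hydrogenation (H2, Pd/C, AcOH) cleaves both benzyl ethers and reduces the formyl group to methyl. The route is rejoined at 23.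

Step 13. Retro-Michael fragment exchange may scramble the methylene bridges, and ring A units may self-condense when retro-Mannich cleavage releases free 15 beside the methylene trione. Fallback: the roles are reversed. Setting out from 25, Mannich reaction with Eschenmoser's salt at the single free carbon of ring B, followed by NaHCO3 work-up, gives 1-[3-[[3-butanoyl-5-[(dimethylamino)methyl]-2,4,6-trihydroxyphenyl]methyl]-2,4-dihydroxy-6-methoxy-5-methylphenyl]butan-1-one F6. Heating F6 with 15 (dioxane, 80 °C) generates the ortho-quinone methide of ring B, which is trapped by the nucleophilic C4 of 15. The route is rejoined at 27.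

Further compounds
F1 | step 3 | 3,5-diethoxy-6,6-dimethylcyclohexa-2,4-dien-1-one | CCOC1=CC(=O)C(C)(C)C(OCC)=C1
F2 | step 3 | filicinic acid (3,5-dihydroxy-6,6-dimethylcyclohexa-2,4-dien-1-one) | OC1=CC(=O)C(C)(C)C(O)=C1
F3 | step 9 | 1-[2,4-bis(benzyloxy)-6-hydroxyphenyl]butan-1-one | CCCC(=O)c1c(O)cc(OCc2ccccc2)cc1OCc1ccccc1
F4 | step 9 | 4,6-bis(benzyloxy)-3-butanoyl-2-hydroxybenzaldehyde | CCCC(=O)c1c(O)c(C=O)c(OCc2ccccc2)cc1OCc1ccccc1
F5 | step 9 | 4,6-bis(benzyloxy)-3-butanoyl-2-methoxybenzaldehyde | CCCC(=O)c1c(OC)c(C=O)c(OCc2ccccc2)cc1OCc1ccccc1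
F6 | step 13 | 1-[3-[[3-butanoyl-5-[(dimethylamino)methyl]-2,4,6-trihydroxyphenyl]methyl]-2,4-dihydroxy-6-methoxy-5-methylphenyl]butan-1-one | CCCC(=O)c1c(OC)c(C)c(O)c(Cc2c(O)c(CN(C)C)c(O)c(C(=O)CCC)c2O)c1O
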